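The route rests on disconnecting the bond between C7, the vinylic CH of the E‑trisubstituted C6=C7 alkene in the 2,6‑dimethylocta‑2,6‑dienyl linker, and C8, the CH2 on the quinone ring. Because C6 carries a methyl group, this alkene is the syn‑methylmetalation product of a terminal alkyne. In one operation, trimethylaluminium adds CH3 and aluminium across the alkyne of the complete (S)‑butenolide 13, and the resulting alkenylalane is coupled under nickel catalysis with chloromethylquinone 18. Three components, the alkene geometry, the methyl branch and the fragment union are thus settled in one flask, giving the target directly. Precursor 13 is the butenolide bearing a 2‑methylhept‑2‑en‑6‑ynyl chain at C5.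

Key step: step 11

Remark: pent‑4‑ynal, isopropenylmagnesium bromide solution, ethyl 2‑[bis(2‑methylphenoxy)phosphoryl]acetate, 5‑bromo‑2‑methylpent‑2‑ene and 4‑methoxy‑2‑methylphenol are taken as catalogue compounds; D‑proline is assumed to give the (S)‑α‑aminoxy aldehyde, the mirror image of the (R) product expected from L‑proline.

Step 1
Reactants: 1 pent‑4‑ynal; 2 isopropenylmagnesium bromide
Product: 3 racemic 2‑methylhept‑1‑en‑6‑yn‑3‑ol
Conditions: CH2=C(CH3)MgBr (1.1 equiv), THF, −78 °C; then H2O/aq. NH4Cl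
Reagents that add atoms: none
Why: Grignard 1,2‑addition to the aldehyde should outrun deprotonation of the terminal alkyne at −78 °C; the carbinol centre may stay racemic because step 2 erases it.

Step 2
Reactants: 3 racemic 2‑methylhept‑1‑en‑6‑yn‑3‑ol
Product: 5 ethyl (E)‑4‑methylnon‑4‑en‑8‑ynoate, via ketene acetal 4 (not isolated)
Conditions: MeC(OEt)3 (6 equiv), EtCO2H (5 mol%), 140 °C, EtOH distilled off
Reagents that add atoms: triethyl orthoacetate, CC(OCC)(OCC)OCC
Why: Johnson–Claisen orthoester rearrangement; the chair [3,3] transition state with the but‑3‑ynyl group equatorial should give the E trisubstituted alkene.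

Step 3
Reactants: 5 ethyl (E)‑4‑methylnon‑4‑en‑8‑ynoate
Product: 6 (E)‑4‑methylnon‑4‑en‑8‑ynal
Conditions: i‑Bu2AlH (1.05 equiv), CH2Cl2, −78 °C; then MeOH, dilute aq. HCl
Reagents that add atoms: none
Why: Partial ester reduction with i‑Bu2AlH stops at the aldehyde because the tetrahedral aluminate is stable at −78 °C and the alkyne is not hydroaluminated at that temperature.

Step 4
Reactants: 7 ethyl 2‑[bis(2‑methylphenoxy)phosphoryl]acetate; 8 5‑bromo‑2‑methylpent‑2‑ene
Product: 9 racemic ethyl 2‑[bis(2‑methylphenoxy)phosphoryl]‑6‑methylhept‑5‑enoate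
Conditions: 7 (1.2 equiv), NaH (1.0 equiv), DMSO, rt; then 8 (1.0 equiv), NaI (10 mol%), 50 °C
Reagents that add atoms: none
Why: SN2 C‑alkylation of the stabilised phosphonoacetate anion by the primary bromide, with iodide catalysis, should install the 4‑methylpent‑3‑enyl group.

Step 5
Reactants: 6 (E)‑4‑methylnon‑4‑en‑8‑ynal; 9 racemic ethyl 2‑[bis(2‑methylphenoxy)phosphoryl]‑6‑methylhept‑5‑enoate
Product: 11 ethyl (2Z,4S,6E)‑6‑methyl‑2‑(4‑methylpent‑3‑en‑1‑yl)‑4‑[(phenylamino)oxy]undeca‑2,6‑dien‑10‑ynoate, via aminoxy aldehyde 10 (not isolated)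
Conditions: PhNO (1.0 equiv, slow addition), D‑proline (20 mol%), MeCN, −20 °C; then cannulated into 9 (1.3 equiv)/NaH (1.3 equiv), THF, −78 → 0 °C
Reagents that add atoms: nitrosobenzene, O=Nc1ccccc1
Why: Proline‑enamine α‑aminoxylation (O‑selective nitroso aldol) should set the C–O stereocentre as S under control of D‑proline, and the Z‑selective Horner–Wadsworth–Emmons olefination with the diaryl phosphonate then places ester and carbinol carbon cis.

Step 6
Reactants: 11 ethyl (2Z,4S,6E)‑6‑methyl‑2‑(4‑methylpent‑3‑en‑1‑yl)‑4‑[(phenylamino)oxy]undeca‑2,6‑dien‑10‑ynoate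
Product: 13 (S)‑5‑[(E)‑2‑methylhept‑2‑en‑6‑yn‑1‑yl]‑3‑(4‑methylpent‑3‑en‑1‑yl)furan‑2(5H)‑one, via hydroxy ester 12 (not isolated)
Conditions: Zn dust, AcOH/THF (1:4), 0 °C → rt; then p‑TsOH·H2O (5 mol%), CH2Cl2, rt
Reagents that add atoms: none
Why: Reductive N–O cleavage by Zn/AcOH frees the γ‑hydroxyl, which lactonises onto the cis ester (transesterification) without touching the C–O stereocentre.

Step 7
Reactants: 14 4‑methoxy‑2‑methylphenol
Product: 15 2‑(hydroxymethyl)‑4‑methoxy‑6‑methylphenol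
Conditions: 37% aq. CH2O (1.5 equiv), NaOH (1.0 equiv), H2O, 25 °C, 48 h; then AcOH to pH 6
Reagents that add atoms: formaldehyde, C=O
Why: Lederer–Manasse hydroxymethylation of the phenoxide can only occur at the single free ortho position, since the para position carries the methoxy group.

Step 8
Reactants: 15 2‑(hydroxymethyl)‑4‑methoxy‑6‑methylphenol
Product: 16 (2,5‑dimethoxy‑3‑methylphenyl)methanol
Conditions: MeI (1.5 equiv), K2CO3 (2 equiv), acetone, reflux
Reagents that add atoms: iodomethane, CI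
Why: Williamson etherification is selective for the phenol because K2CO3 deprotonates only the phenolic O–H and not the benzylic alcohol.

Step 9
Reactants: 16 (2,5‑dimethoxy‑3‑methylphenyl)methanol
Product: 17 1‑(chloromethyl)‑2,5‑dimethoxy‑3‑methylbenzene
Conditions: SOCl2 (1.2 equiv), CH2Cl2, 0 °C → rt
Reagents that add atoms: thionyl chloride, O=S(Cl)Cl
Why: Chlorodehydroxylation of an electron‑rich benzylic alcohol via its chlorosulfite should be fast and clean.

Step 10
Reactants: 17 1‑(chloromethyl)‑2,5‑dimethoxy‑3‑methylbenzene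
Product: 18 2‑(chloromethyl)‑6‑methylcyclohexa‑2,5‑diene‑1,4‑dione
Conditions: (NH4)2Ce(NO3)6 (2.5 equiv), MeCN/H2O (2:1), 0 °C, 20 min; used at once
Reagents that add atoms: water, O
Why: Oxidative demethylation of the hydroquinone dimethyl ether by (NH4)2Ce(NO3)6 gives the para‑quinone, and the chloromethyl group should survive the short, cold aqueous contact.

Step 11
Reactants: 13 (S)‑5‑[(E)‑2‑methylhept‑2‑en‑6‑yn‑1‑yl]‑3‑(4‑methylpent‑3‑en‑1‑yl)furan‑2(5H)‑one; 18 2‑(chloromethyl)‑6‑methylcyclohexa‑2,5‑diene‑1,4‑dione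
Product: 20 (5S)‑5‑[(2E,6E)‑2,6‑dimethyl‑8‑(5‑methyl‑3,6‑dioxocyclohexa‑1,4‑dien‑1‑yl)octa‑2,6‑dien‑1‑yl]‑3‑(4‑methylpent‑3‑en‑1‑yl)furan‑2(5H)‑one, via alkenylalane 19 (not isolated)
Conditions: AlMe3 (3.0 equiv), Cp2ZrCl2 (20 mol%), H2O (1.0 equiv), CH2Cl2, −20 °C; volatiles removed in vacuo; then 18 (1.1 equiv), NiCl2(PPh3)2 (5 mol%)/n‑BuLi (10 mol%), THF, −20 → 0 °C
Reagents that add atoms: trimethylaluminium, C[Al](C)C
Why: Cp2ZrCl2‑catalysed methylalumination adds CH3 to the internal and AlMe2 to the terminal alkyne carbon of 13 in a syn fashion, giving the (E)‑2‑methylalkenylalane 19 with the C6 methyl and the C6=C7 geometry already in place. After removal of excess AlMe3, zerovalent nickel (from NiCl2(PPh3)2 and n‑BuLi) inserts into the activated C–Cl bond of 18, the alkenyl group passes from aluminium to nickel with retention, and reductive elimination forms the C7–C8 bond. The closest known reaction type is the zirconium‑catalysed carboalumination/Negishi‑type coupling of alkenylalanes with benzylic chlorides and chloromethylquinones used for prenylated quinones. No ring is closed and no stereocentre is created; the remote C5 stereocentre of the butenolide is not touched, and the E alkene is controlled by the syn addition and the stereoretentive coupling. The step needs methyl delivery to the internal alkyne carbon (secured by the terminal alkyne), chemoselectivity for the alkyne over the two trisubstituted alkenes and the lactone (secured by the short, cold, water‑accelerated carboalumination), and substitution at CH2Cl instead of addition to the quinone (secured by nickel catalysis at −20 °C and the absence of free AlMe3).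

Compound list
1 | pent‑4‑ynal | C#CCCC=O | starting material
2 | isopropenylmagnesium bromide | CC(=C)[Mg]Br | starting material
3 | racemic 2‑methylhept‑1‑en‑6‑yn‑3‑ol | C=C(C)C(O)CCC#C | intermediate
4 | 3‑[(1‑ethoxyethenyl)oxy]‑2‑methylhept‑1‑en‑6‑yne (ketene acetal) | C=C(OCC)OC(CCC#C)C(C)=C | intermediate (not isolated)
5 | ethyl (E)‑4‑methylnon‑4‑en‑8‑ynoate | CCOC(=O)CC/C(C)=C/CCC#C | intermediate
6 | (E)‑4‑methylnon‑4‑en‑8‑ynal | O=CCC/C(C)=C/CCC#C | intermediate
7 | ethyl 2‑[bis(2‑methylphenoxy)phosphoryl]acetate | CCOC(=O)CP(=O)(Oc1ccccc1C)Oc1ccccc1C | starting material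
8 | 5‑bromo‑2‑methylpent‑2‑ene | CC(C)=CCCBr | starting material
9 | racemic ethyl 2‑[bis(2‑methylphenoxy)phosphoryl]‑6‑methylhept‑5‑enoate | CCOC(=O)C(CCC=C(C)C)P(=O)(Oc1ccccc1C)Oc1ccccc1C | intermediate
10 | (2S,4E)‑4‑methyl‑2‑[(phenylamino)oxy]non‑4‑en‑8‑ynal | O=C[C@@H](ONc1ccccc1)C/C(C)=C/CCC#C | intermediate (not isolated)
11 | ethyl (2Z,4S,6E)‑6‑methyl‑2‑(4‑methylpent‑3‑en‑1‑yl)‑4‑[(phenylamino)oxy]undeca‑2,6‑dien‑10‑ynoate | CCOC(=O)/C(CCC=C(C)C)=C\[C@@H](ONc1ccccc1)C/C(C)=C/CCC#C | intermediate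
12 | ethyl (2Z,4S,6E)‑4‑hydroxy‑6‑methyl‑2‑(4‑methylpent‑3‑en‑1‑yl)undeca‑2,6‑dien‑10‑ynoate | CCOC(=O)/C(CCC=C(C)C)=C\[C@@H](O)C/C(C)=C/CCC#C | intermediate (not isolated)
13 | (S)‑5‑[(E)‑2‑methylhept‑2‑en‑6‑yn‑1‑yl]‑3‑(4‑methylpent‑3‑en‑1‑yl)furan‑2(5H)‑one | CC(C)=CCCC1=C[C@H](C/C(C)=C/CCC#C)OC1=O | intermediate
14 | 4‑methoxy‑2‑methylphenol | COc1ccc(O)c(C)c1 | starting material
15 | 2‑(hydroxymethyl)‑4‑methoxy‑6‑methylphenol | COc1cc(C)c(O)c(CO)c1 | intermediate
16 | (2,5‑dimethoxy‑3‑methylphenyl)methanol | COc1cc(C)c(OC)c(CO)c1 | intermediate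
17 | 1‑(chloromethyl)‑2,5‑dimethoxy‑3‑methylbenzene | COc1cc(C)c(OC)c(CCl)c1 | intermediate
18 | 2‑(chloromethyl)‑6‑methylcyclohexa‑2,5‑diene‑1,4‑dione | ClCC1=CC(=O)C=C(C)C1=O | intermediate
19 | dimethyl{(1E,5E)‑2,6‑dimethyl‑7‑[(2S)‑4‑(4‑methylpent‑3‑en‑1‑yl)‑5‑oxo‑2,5‑dihydrofuran‑2‑yl]hepta‑1,5‑dien‑1‑yl}alane | C[Al](C)/C=C(\C)CC/C=C(\C)C[C@H]1C=C(CCC=C(C)C)C(=O)O1 | intermediate (not isolated)
20 | (5S)‑5‑[(2E,6E)‑2,6‑dimethyl‑8‑(5‑methyl‑3,6‑dioxocyclohexa‑1,4‑dien‑1‑yl)octa‑2,6‑dien‑1‑yl]‑3‑(4‑methylpent‑3‑en‑1‑yl)furan‑2(5H)‑one | CC(C)=CCCC1=C[C@H](C/C(C)=C/CC/C(C)=C/CC2=CC(=O)C=C(C)C2=O)OC1=O | target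

Total step count: 11.
Longest linear sequence: 6 steps (steps 1, 2, 3, 5, 6 and 11, from pent‑4‑ynal).

Steps most likely to fail

Step 11. The alkenylalane or residual methylaluminium species may add to, or transfer electrons to, the free quinone (two unsubstituted ring positions, two carbonyls), and the quinone may sequester the nickel catalyst, so that substitution at CH2Cl is outrun. The fallback sets out from 13 and 17 and comes back at 20. Alkyne 13 is carboaluminated as before (AlMe3, Cp2ZrCl2, CH2Cl2), and alkenylalane 19 is coupled with the protected benzylic chloride 17 under Pd(PPh3)4 catalysis in THF at rt. This should give (5S)‑5‑[(2E,6E)‑8‑(2,5‑dimethoxy‑3‑methylphenyl)‑2,6‑dimethylocta‑2,6‑dien‑1‑yl]‑3‑(4‑methylpent‑3‑en‑1‑yl)furan‑2(5H)‑one F1. Oxidative demethylation of F1 with (NH4)2Ce(NO3)6 in MeCN/H2O at 0 °C, which should tolerate the trisubstituted alkenes and the butenolide, then gives 20.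

Step 5. Base‑mediated enolisation of the α‑aminoxy aldehyde may erode the enantiopurity, and Z control with the α‑branched phosphonate may be incomplete, leaving material that cannot lactonise. The fallback sets out from 6 (and uses 8) and comes back at 13. Triethyl phosphonoacetate (CCOC(=O)CP(=O)(OCC)OCC) is alkylated with 8 (NaH, DMSO) to give ethyl 2‑(diethoxyphosphoryl)‑6‑methylhept‑5‑enoate F2. Aminoxy aldehyde 10, made from 6 as in step 5, is olefinated with F2 under mild LiCl/DBU Horner–Wadsworth–Emmons conditions (MeCN, 0 °C). This should give mainly ethyl (2E,4S,6E)‑6‑methyl‑2‑(4‑methylpent‑3‑en‑1‑yl)‑4‑[(phenylamino)oxy]undeca‑2,6‑dien‑10‑ynoate F3, whose alkene geometry no longer matters. Zn/AcOH then gives ethyl (2E,4S,6E)‑4‑hydroxy‑6‑methyl‑2‑(4‑methylpent‑3‑en‑1‑yl)undeca‑2,6‑dien‑10‑ynoate F4. Irradiation (254 nm, MeCN) with p‑TsOH (cat.) equilibrates the enoate geometry, and the Z isomer 12 is drained by lactonisation to 13.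

Step 7. The hydroxymethylated phenoxide may condense further with unreacted phenol through an ortho‑quinone methide, giving diarylmethanes instead of stopping at mono‑hydroxymethylation. The fallback sets out from 14 and comes back at 16. Magnesium‑mediated ortho‑formylation (MgCl2, Et3N, paraformaldehyde, MeCN, reflux) should give 2‑hydroxy‑5‑methoxy‑3‑methylbenzaldehyde F5. O‑Methylation (MeI, K2CO3, DMF) gives 2,5‑dimethoxy‑3‑methylbenzaldehyde F6, and NaBH4 in MeOH reduces it to 16.

Further compounds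
F1 | step 11 | (5S)‑5‑[(2E,6E)‑8‑(2,5‑dimethoxy‑3‑methylphenyl)‑2,6‑dimethylocta‑2,6‑dien‑1‑yl]‑3‑(4‑methylpent‑3‑en‑1‑yl)furan‑2(5H)‑one | CC(C)=CCCC1=C[C@H](C/C(C)=C/CC/C(C)=C/Cc2cc(OC)cc(C)c2OC)OC1=O
F2 | step 5 | ethyl 2‑(diethoxyphosphoryl)‑6‑methylhept‑5‑enoate | CCOC(=O)C(CCC=C(C)C)P(=O)(OCC)OCC
F3 | step 5 | ethyl (2E,4S,6E)‑6‑methyl‑2‑(4‑methylpent‑3‑en‑1‑yl)‑4‑[(phenylamino)oxy]undeca‑2,6‑dien‑10‑ynoate | CCOC(=O)/C(CCC=C(C)C)=C/[C@@H](ONc1ccccc1)C/C(C)=C/CCC#C
F4 | step 5 | ethyl (2E,4S,6E)‑4‑hydroxy‑6‑methyl‑2‑(4‑methylpent‑3‑en‑1‑yl)undeca‑2,6‑dien‑10‑ynoate | CCOC(=O)/C(CCC=C(C)C)=C/[C@@H](O)C/C(C)=C/CCC#C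
F5 | step 7 | 2‑hydroxy‑5‑methoxy‑3‑methylbenzaldehyde | COc1cc(C)c(O)c(C=O)c1
F6 | step 7 | 2,5‑dimethoxy‑3‑methylbenzaldehyde | COc1cc(C)c(OC)c(C=O)c1
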